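## Analysis of the target

3-Hydroxyglabrol (21) is a 2,3-trans-dihydroflavonol: a benzopyran-4-one (ring A fused to the oxygen heterocycle, ring C) with the ring B aryl group on C2 and a hydroxyl on C3. Ring A carries a free hydroxyl at C7 and a prenyl (3-methylbut-2-en-1-yl) group at C8, wedged between O7 and the ring oxygen O1. Ring B carries a 4'-hydroxyl and a 3'-prenyl group, and C5 is unsubstituted. The only stereocentres are C2 and C3, both R, with the aryl group and the hydroxyl trans. This is also the thermodynamically preferred arrangement, so only the absolute configuration at C2 has to be imposed by a reagent; C3 can follow from it. The sensitive groups are the two trisubstituted alkenes, the β-aryloxy ketone and the α-ketol. The alkenes rule out hydrogenation, peracids, electrophilic halogen and strong acid, which would add the neighbouring phenols to give chromans. The β-aryloxy ketone opens in base to a 2'-hydroxychalcone and so scrambles C2, more easily once O4' is free, and the α-ketol is easily dehydrogenated to the flavonol. The synthesis is hard for two reasons: the C8 prenyl group must be placed regiospecifically between two oxygens, and both stereocentres must be introduced late under conditions that spare all of the above. The strategy rests on C4. It is a single carbonyl carbon bridging C4a of ring A and the two-carbon unit C3–C2 that bears ring B, with O1 ortho to C4a. Ring C can therefore be assembled from an ortho-iodophenol, a one-carbon unit at the carbonyl oxidation level and an arylacetylene, giving a flat flavone whose C2=C3 bond is the handle for both stereocentres.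

## Retrosynthetic reasoning

21 back to 20. The two O–CH2 acetal bonds are cut last. Both phenols stay masked as methoxymethyl ethers through all metal-mediated and enolate steps, because a free 4'-hydroxyl would labilise the C2–O1 bond and free phenols would quench the enolate. The forward step must remove two aryl acetals without protonating the prenyl groups.

20 back to 18. The C3–O bond is cut. C3 is the only enolisable position of flavanone 18, and the C2 aryl group shields one face of enolate 19, so an electrophilic oxygen donor should enter trans. The second stereocentre comes from substrate control; the forward reaction has to run cold enough that the enolate does not expel O1.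

18 back to 16. The C2–H bond is cut, which removes the last stereocentre and leads to the achiral, robust flavone 16. The forward reaction is an enantioselective 1,4-hydride addition that passes through silyl enol ether 17. This concentrates all stereochemical risk in one catalytic step on a stable substrate.

16 back to 7, 12 and 13. Three bonds of ring C are cut together: C4a–C4, C4–C3 and O1–C2. C4 becomes carbon monoxide 13, ring A with O1 becomes iodophenol 7, and C2–C3 with ring B becomes arylacetylene 12. The cut is made here because it divides the molecule into two aromatic halves of similar size, neither with a stereocentre, and uses the carbonyl carbon as the joining atom. The forward reaction must take up CO before coupling (ynone 14) and close through the amine adduct 15 in the six-membered mode.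

7 back to 6, 4, 3, 2 and 1. The prenyl group is traced to an allyl group (cross-metathesis at the alkene), and the C8–allyl bond to the allyl ether 4 of the oxygen that becomes O1 (Claisen rearrangement through dienone 5). The C–I bond is traced to iodination of the mono-acetal 2 of resorcinol 1. The order matters. Electrophilic iodination of a phenol that already has an ortho prenyl group would be diverted into iodoetherification of the electron-rich alkene, so the iodine is introduced before any alkene is present. Once iodine blocks one ortho position, the sigmatropic shift can deliver carbon only to C8, which settles the regiochemistry between the two oxygens.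

12 back to 11, 10, 8 and 9. The alkyne is traced to aldehyde 11 by one-carbon homologation, the acetal to phenol 10, and the C3'–prenyl bond to C-alkylation of 4-hydroxybenzaldehyde 8 with prenyl bromide 9. The para position of 8 is blocked and its two ortho positions are equivalent, so only one C-prenyl isomer can form.

## Alternatives that were turned down

Alternative 1: Ring A (at C4a–C5) and ring C (at O1–C2) are both opened, which leads to the acyclic epoxy tetracarbonyl compound A1. In the forward step mild base would close ring A by aldol condensation and aromatisation, and the new C8a phenoxide would then open the epoxide at the benzylic carbon C2 with inversion to give the mono-silylated target A2. In its favour, both stereocentres come from one trans-epoxide, so no late enolate oxidation is needed, and ring A is formed with its oxygen pattern in place. Against it, A1 has three acidic C–H sites, four electrophilic carbonyls and a base-sensitive epoxy ketone. Nothing enforces the one aldol mode that is wanted. The phenoxide can open the epoxide at C3 in a five-membered closure (a benzofuranone) as well as at C2. A1 itself would need a long linear sequence of masked carbonyls. On stereocontrol this route is stronger than the chosen one. The chosen route offers instead a union of two simple aromatic pieces and CO (13) with unambiguous regiochemistry, and far fewer steps to the ring system.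

Alternative 2: C3–C4 and O1–C2 are cut in a formal [4+2] sense, giving salicylaldehyde A3 and the (E)-enol acetate A4. In the forward step A3 and an orthoformate would form, under a chiral phosphoric acid, a 4-methoxy ortho-quinone methide cation that adds A4 to give the 2,3-trans-4-methoxyflavan-3-yl acetate A5 as C4 epimers. In its favour, one convergent step sets both stereocentres and the C3–O bond, the trans relationship follows from the alkene geometry, and no basic enolate is involved. Against it, A5 is at the flavan oxidation level at C4. Turning the C4 methyl ether into the ketone, next to an acetoxy group and on electron-rich, prenylated rings, adds steps and a difficult oxidation. The regiochemistry depends on the styrene polarisation of A4 winning over its enol-ester polarisation. Enantiocontrol must come from an ion pair alone, and the cationic medium invites capture by the prenyl alkenes. This route is stronger on stereochemical economy. The chosen route has C4 at its final oxidation state from the start and uses achiral, well-understood bond formations up to flavone 16.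

Alternative 3: The C3=C4 bond is cut, leading to diene A6, a silyl enol ether whose neighbouring aryl ether oxygen carries an (S)-1-arylallyl group. Ring-closing metathesis would give the 4-silyloxy-2H-chromene A7, the enol ether of the (2S)-flavanone. In its favour, C2 is set before ring closure and A7 is exactly the enol ether needed for oxidation at C3, so neither an asymmetric reduction nor a strong base is required. Against it, both prenyl groups are metathesis-competent. The C8 prenyl alkene lies within reach of the vinyl group and can close a seven-membered ring instead, so the prenyl groups would have to be introduced afterwards or masked. The doubly activated secondary aryl ether in A6 is prone to ionisation and sigmatropic shifts, and making it enantioselectively on a 2,6-disubstituted phenol is hard. The endgame is as short as or shorter than the chosen one. The chosen route keeps the prenyl groups as inert spectators in every step and forms ring C by chemistry that does not touch them.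

Key step: step 9

Assumption: the ligand antipode that delivers hydride to the Re face of C2 in step 10 is taken to be (S)-DTBM-SEGPHOS; if the reduction shows the opposite sense, the (R)-ligand is used with no other change.

## Route

Step 1
Reactants: 1 resorcinol
Product: 2 3-(methoxymethoxy)phenol
Conditions: NaH (1.0 equiv), MOMCl (1.0 equiv), DMF, 0 °C to rt
Reagents that add atoms: chloromethyl methyl ether, COCCl
Why: O-alkylation of the monophenoxide (Williamson type); the two hydroxyls are equivalent, so one equivalent of base and electrophile should give mainly the mono-acetal, with unreacted 1 and the bis-acetal separable and recyclable.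

Step 2
Reactants: 2 3-(methoxymethoxy)phenol
Product: 3 2-iodo-5-(methoxymethoxy)phenol
Conditions: I2 (1.0 equiv), NaHCO3, THF/H2O, 0 °C
Reagents that add atoms: iodine, II
Why: Electrophilic aromatic iodination of the phenoxide; for 3-alkoxyphenols under bicarbonate the usual main site is the ortho carbon of the free phenol that is para to the ether oxygen, and the acetal is stable to the weakly basic medium; no alkene is yet present to compete for the electrophile.

Step 3
Reactants: 3 2-iodo-5-(methoxymethoxy)phenol
Product: 4 2-(allyloxy)-1-iodo-4-(methoxymethoxy)benzene
Conditions: allyl bromide, K2CO3, acetone, reflux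
Reagents that add atoms: allyl bromide, C=CCBr
Why: Williamson ether synthesis on an acidic ortho-iodophenol with a reactive allylic halide; nothing else in the molecule is alkylated under carbonate.

Step 4
Reactants: 4 2-(allyloxy)-1-iodo-4-(methoxymethoxy)benzene
Product: 6 2-allyl-6-iodo-3-(methoxymethoxy)phenol, via ortho-dienone 5 (not isolated)
Conditions: PhNEt2, 190 °C
Reagents that add atoms: none
Why: Aromatic Claisen rearrangement; the [3,3] shift can rearomatise only from the unsubstituted ortho carbon, the one between the two oxygens, so dienone 5 tautomerises to a single allylphenol, while migration to the iodinated carbon is reversible and unproductive; the basic amine solvent protects the acetal.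

Step 5
Reactants: 6 2-allyl-6-iodo-3-(methoxymethoxy)phenol
Product: 7 6-iodo-3-(methoxymethoxy)-2-(3-methylbut-2-en-1-yl)phenol
Conditions: 2-methyl-2-butene (excess), RuCl2(=CHPh)(PCy3)(H2IMes) (3 mol %), CH2Cl2, 40 °C, sealed tube
Reagents that add atoms: 2-methyl-2-butene, CC=C(C)C
Why: Olefin cross-metathesis of a terminal allylarene with an excess of a trisubstituted alkene, which transfers the isopropylidene unit and releases propene; the second-generation Grubbs catalyst tolerates the free phenol and the aryl iodide, and the trisubstituted product is not consumed further.

Step 6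
Reactants: 8 4-hydroxybenzaldehyde; 9 prenyl bromide
Product: 10 4-hydroxy-3-(3-methylbut-2-en-1-yl)benzaldehyde
Conditions: KOH (aq), rt
Reagents that add atoms: none
Why: C-alkylation of a phenoxide in water, where hydrogen bonding to oxygen disfavours O-alkylation; the para position is blocked and the two ortho positions are equivalent, so only one C-prenyl isomer can form and the O-prenyl ether is removed by base extraction.

Step 7
Reactants: 10 4-hydroxy-3-(3-methylbut-2-en-1-yl)benzaldehyde
Product: 11 4-(methoxymethoxy)-3-(3-methylbut-2-en-1-yl)benzaldehyde
Conditions: MOMCl, i-Pr2NEt, CH2Cl2, 0 °C to rt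
Reagents that add atoms: chloromethyl methyl ether, COCCl
Why: Acetal protection of an acidic para-formyl phenol with an amine base; aldehyde and alkene are untouched.

Step 8
Reactants: 11 4-(methoxymethoxy)-3-(3-methylbut-2-en-1-yl)benzaldehyde
Product: 12 4-ethynyl-1-(methoxymethoxy)-2-(3-methylbut-2-en-1-yl)benzene
Conditions: dimethyl (1-diazo-2-oxopropyl)phosphonate, K2CO3, MeOH, rt
Reagents that add atoms: dimethyl (1-diazo-2-oxopropyl)phosphonate, COP(=O)(OC)C(=[N+]=[N-])C(C)=O
Why: Seyferth–Gilbert homologation in the Ohira–Bestmann variant; methanolysis of the reagent gives the diazomethylphosphonate anion, which olefinates the aldehyde, and loss of N2 with a 1,2-hydrogen shift gives the terminal alkyne under conditions that leave acetal and prenyl group alone.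

Step 9
Reactants: 7 6-iodo-3-(methoxymethoxy)-2-(3-methylbut-2-en-1-yl)phenol; 12 4-ethynyl-1-(methoxymethoxy)-2-(3-methylbut-2-en-1-yl)benzene; 13 carbon monoxide
Product: 16 7,4'-bis(methoxymethoxy)-8,3'-diprenylflavone, via ortho-hydroxyaryl ynone 14 (not isolated), via diethylamino enone 15 (not isolated)
Conditions: PdCl2(PPh3)2 (5 mol %), CO (20 bar), Et2NH, 120 °C
Reagents that add atoms: none
Why: The divalent palladium precatalyst is reduced in the flask to zerovalent palladium, which inserts into the C–I bond of 7; CO then inserts to give an aroylpalladium iodide, a step favoured by the electron-rich ring. The amine deprotonates alkyne 12, the alkynyl group passes to palladium, and reductive elimination forms C4–C3 in ynone 14, C4a–C4 having been made in the insertion. Diethylamine adds to the ynone to give enaminone 15, and the phenol oxygen attacks the amine-bearing carbon and expels the amine, forming O1–C2 and closing ring C in the 6-endo mode. The closest known reaction type is the palladium-catalysed carbonylative Sonogashira coupling of ortho-iodophenols with terminal arylacetylenes in a secondary amine, which ends in flavones. No stereocentre is formed. Two selectivities are needed: CO uptake before coupling (direct coupling would lead to a 2-arylbenzofuran), which the CO pressure and the donor-substituted aryl group secure, and six-membered instead of five-membered closure (an aurone), which the enaminone secures because its β-carbon is the only electrophilic site. The prenyl double bonds are trisubstituted and do not insert into aryl- or acylpalladium species, the C8 prenyl group is meta to the iodide and cannot cyclise onto it, and the acetals are inert to amine.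

Step 10
Reactants: 16 7,4'-bis(methoxymethoxy)-8,3'-diprenylflavone
Product: 18 (2S)-7,4'-bis(methoxymethoxy)-8,3'-diprenylflavanone, via silyl enol ether 17 (not isolated)
Conditions: Cu(OAc)2 (5 mol %), (S)-DTBM-SEGPHOS (5.5 mol %), (EtO)2MeSiH (2 equiv), toluene, 0 °C to rt; then NH4F, MeOH
Reagents that add atoms: none
Why: Proposed new method: a bisphosphine-ligated hydride of monovalent copper, formed from Cu(OAc)2 and the silane, should add hydride to C2 and copper to the enone oxygen (1,4-hydrocupration), and silyl transfer from the silane should release silyl enol ether 17 and regenerate the hydride; the bulky C2-symmetric ligand distinguishes the two faces of the flat benzopyranone, whose C2 carries an aryl group on one side and the ring oxygen on the other, and hydride delivery to the Re face of C2 gives the 2S centre; the closest known reaction type is the asymmetric copper hydride conjugate reduction of β,β-disubstituted enones, β-aryl unsaturated esters and lactones and 2-alkylchromones, which has not been shown on 2-aryl-4-chromenones; leaving out a proton source keeps the ketone masked as 17 until the fluoride work-up and so prevents 1,2-reduction.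

Step 11
Reactants: 18 (2S)-7,4'-bis(methoxymethoxy)-8,3'-diprenylflavanone
Product: 20 (2R,3R)-3-hydroxy-7,4'-bis(methoxymethoxy)-8,3'-diprenylflavanone, via lithium enolate 19 (not isolated)
Conditions: LiN(SiMe3)2 (1.1 equiv), THF, −78 °C; 2-(phenylsulfonyl)-3-phenyloxaziridine (1.3 equiv), −78 °C; AcOH quench at −78 °C
Reagents that add atoms: 2-(phenylsulfonyl)-3-phenyloxaziridine, O=S(=O)(c1ccccc1)N1OC1c1ccccc1
Why: Enolate hydroxylation with an N-sulfonyloxaziridine; C3 is the only α-position and the cold lithium enolate 19 should be slow to expel O1, so C2 keeps its configuration (its descriptor changes from S to R only because C3 gains priority). Oxygen is transferred to the enolate face anti to the C2 aryl group, which sets C3 trans to C2, and the trans isomer is also the thermodynamic one; the prenyl alkenes are not epoxidised by this reagent at −78 °C.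

Step 12
Reactants: 20 (2R,3R)-3-hydroxy-7,4'-bis(methoxymethoxy)-8,3'-diprenylflavanone
Product: 21 3-hydroxyglabrol, (2R,3R)-3,7-dihydroxy-2-[4-hydroxy-3-(3-methylbut-2-en-1-yl)phenyl]-8-(3-methylbut-2-en-1-yl)chroman-4-one
Conditions: HCl (3 M aq), MeOH, 40 °C
Reagents that add atoms: none
Why: Acid-catalysed acetal exchange with methanol; aryl methoxymethyl ethers should cleave in dilute acid at mild temperature, below the severity at which a prenyl group adds its neighbouring phenol or the C2–O1 bond ionises, and neither stereocentre is involved.

## Compound list

1 | resorcinol (benzene-1,3-diol) | Oc1cccc(O)c1 | starting material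
2 | 3-(methoxymethoxy)phenol | COCOc1cccc(O)c1 | intermediate
3 | 2-iodo-5-(methoxymethoxy)phenol | COCOc1ccc(I)c(O)c1 | intermediate
4 | 2-(allyloxy)-1-iodo-4-(methoxymethoxy)benzene | C=CCOc1cc(OCOC)ccc1I | intermediate
5 | 6-allyl-2-iodo-5-(methoxymethoxy)cyclohexa-2,4-dien-1-one (racemic, not isolated) | O=C1C(I)=CC=C(OCOC)C1CC=C | intermediate
6 | 2-allyl-6-iodo-3-(methoxymethoxy)phenol | C=CCc1c(OCOC)ccc(I)c1O | intermediate
7 | 6-iodo-3-(methoxymethoxy)-2-(3-methylbut-2-en-1-yl)phenol | CC(C)=CCc1c(OCOC)ccc(I)c1O | intermediate
8 | 4-hydroxybenzaldehyde | O=Cc1ccc(O)cc1 | starting material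
9 | prenyl bromide (1-bromo-3-methylbut-2-ene) | CC(C)=CCBr | starting material
10 | 4-hydroxy-3-(3-methylbut-2-en-1-yl)benzaldehyde | CC(C)=CCc1cc(C=O)ccc1O | intermediate
11 | 4-(methoxymethoxy)-3-(3-methylbut-2-en-1-yl)benzaldehyde | CC(C)=CCc1cc(C=O)ccc1OCOC | intermediate
12 | 4-ethynyl-1-(methoxymethoxy)-2-(3-methylbut-2-en-1-yl)benzene | C#Cc1ccc(OCOC)c(CC=C(C)C)c1 | intermediate
13 | carbon monoxide | [C-]#[O+] | starting material
14 | 1-[2-hydroxy-4-(methoxymethoxy)-3-prenylphenyl]-3-[4-(methoxymethoxy)-3-prenylphenyl]prop-2-yn-1-one (not isolated) | CC(C)=CCc1cc(C#CC(=O)c2ccc(OCOC)c(CC=C(C)C)c2O)ccc1OCOC | intermediate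
15 | (E)-3-(diethylamino)-1-[2-hydroxy-4-(methoxymethoxy)-3-prenylphenyl]-3-[4-(methoxymethoxy)-3-prenylphenyl]prop-2-en-1-one (not isolated) | CCN(CC)C(=C/C(=O)c1ccc(OCOC)c(CC=C(C)C)c1O)/c1ccc(OCOC)c(CC=C(C)C)c1 | intermediate
16 | 7,4'-bis(methoxymethoxy)-8,3'-diprenylflavone; 7-(methoxymethoxy)-2-[4-(methoxymethoxy)-3-(3-methylbut-2-en-1-yl)phenyl]-8-(3-methylbut-2-en-1-yl)-4H-chromen-4-one | CC(C)=CCc1cc(-c2cc(=O)c3ccc(OCOC)c(CC=C(C)C)c3o2)ccc1OCOC | intermediate
17 | (2S)-4-[diethoxy(methyl)silyloxy]-7-(methoxymethoxy)-2-[4-(methoxymethoxy)-3-prenylphenyl]-8-prenyl-2H-chromene (not isolated) | CC(C)=CCc1cc([C@H]2Oc3c(ccc(OCOC)c3CC=C(C)C)C(O[Si](C)(OCC)OCC)=C2)ccc1OCOC | intermediate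
18 | (2S)-7,4'-bis(methoxymethoxy)-8,3'-diprenylflavanone | CC(C)=CCc1cc([C@H]2Oc3c(ccc(OCOC)c3CC=C(C)C)C(=O)C2)ccc1OCOC | intermediate
19 | lithium (2S)-7-(methoxymethoxy)-2-[4-(methoxymethoxy)-3-prenylphenyl]-8-prenyl-2H-chromen-4-olate (not isolated) | CC(C)=CCc1cc([C@H]2Oc3c(ccc(OCOC)c3CC=C(C)C)C([O-])=C2)ccc1OCOC.[Li+] | intermediate
20 | (2R,3R)-3-hydroxy-7,4'-bis(methoxymethoxy)-8,3'-diprenylflavanone | CC(C)=CCc1cc([C@H]2Oc3c(ccc(OCOC)c3CC=C(C)C)C(=O)[C@@H]2O)ccc1OCOC | intermediate
21 | 3-hydroxyglabrol, (2R,3R) | CC(C)=CCc1cc([C@H]2Oc3c(ccc(O)c3CC=C(C)C)C(=O)[C@@H]2O)ccc1O | target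

## Step count and risk

Total step count: 12. Longest linear sequence: 9 steps (steps 1 to 5, then 9 to 12); ring B is made in a 3-step branch (steps 6 to 8).

Step 10, asymmetric conjugate reduction. The 2-aryl group makes C2 more hindered and more conjugated than in the substrates on which this reduction is established. Hydride transfer may therefore be slow, or facial discrimination poor. The copper enolate may also expel O1 before it is silylated, which would erode the configuration at C2 and open the way to over-reduction. The fallback uses only established reactions and does not pass through the flavone; it sets out from 7 and 11 and returns at 18. Iodophenol 7 is converted with n-BuLi (2.1 equiv, THF, −78 °C) and N-methoxy-N-methylacetamide into 1-[2-hydroxy-4-(methoxymethoxy)-3-prenylphenyl]ethanone F1. Claisen–Schmidt condensation of this ketone with aldehyde 11 (KOH, EtOH, rt) should give the (E)-2'-hydroxychalcone F2. Oxa-Michael closure (NaOAc, EtOH, reflux) should give the racemic 7,4'-bis(methoxymethoxy)-8,3'-diprenylflavanone F3. Kinetic resolution by asymmetric transfer hydrogenation (Cp*RhCl[(R,R)-TsDPEN], HCO2H/Et3N, EtOAc, rt) should then reduce the (2R)-ketone faster, to the cis-(2R,4R)-flavan-4-ol F4, and leave the (2S)-ketone 18. The sense of the resolution would have to be confirmed, and half of the material is lost.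

Step 9, the key step. The iodide is electron-rich and flanked by a free phenol, so oxidative addition is slow. The most likely failures are capture of the aroylpalladium intermediate by the amine solvent (amide formation) and coupling without CO uptake followed by closure to a benzofuran. The fallback builds the ynone without palladium or CO, taking C4 from a formamide; it sets out from 7 and 12 and returns at 14 and then 16. Iodophenol 7 is treated with n-BuLi (2.1 equiv, THF, −78 °C) and DMF to give 2-hydroxy-4-(methoxymethoxy)-3-prenylbenzaldehyde F5. Addition of the lithium acetylide of 12 (n-BuLi, 2.2 equiv of acetylide, THF, −78 to 0 °C) gives the racemic propargylic alcohol 1-[2-hydroxy-4-(methoxymethoxy)-3-prenylphenyl]-3-[4-(methoxymethoxy)-3-prenylphenyl]prop-2-yn-1-ol F6. Oxidation with MnO2 (CH2Cl2, rt) gives ynone 14, now isolated, and Et2NH in EtOH at 40 °C closes it through 15 to flavone 16.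

Step 11, enolate hydroxylation. The enolate can open ring C by expelling O1, which loses the configuration at C2. It can also add to the sulfonimine formed from the oxidant, and the product alkoxide can be dehydrogenated to the flavonol. The fallback avoids any free enolate; it sets out from 17 and returns at 20. Step 10 is run without the fluoride work-up, and the solution of silyl enol ether 17 is treated with dimethyldioxirane (1.0 equiv, acetone/CH2Cl2, −78 °C) in a Rubottom oxidation. The enol ether is far more electron-rich than the prenyl alkenes and should react first, anti to the C2 aryl group, to give the (2R,3R)-3-[diethoxy(methyl)silyloxy]flavanone F7. NH4F in MeOH then gives 20.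

Step 12, acetal removal. The C7 acetal is flanked by the prenyl group and may cleave slowly. Longer acid exposure would let the freed phenols add to their neighbouring prenyl groups, and would let C2 lose configuration through reversible opening of ring C once O4' is free. The fallback replaces protic solvolysis by aprotic Lewis-acid activation with capture of the acetal carbon by a thiol (ZnBr2, n-PrSH, CH2Cl2, 0 °C, minutes). No Brønsted acid is then present to protonate an alkene. It sets out from 20 and returns directly at 21, with no new intermediate (F0).

Step 6, direct C-prenylation. The phenoxide is ambident and the product is more electron-rich than 8, so O-alkylation and a second alkylation lower the throughput. The fallback is the regiospecific sequence used for ring A; it sets out from 8 and returns at 10. Allylation (allyl bromide, K2CO3, acetone) gives 4-(allyloxy)benzaldehyde F8. Claisen rearrangement (neat, 200 °C) gives 3-allyl-4-hydroxybenzaldehyde F9. Cross-metathesis with 2-methyl-2-butene (RuCl2(=CHPh)(PCy3)(H2IMes), CH2Cl2, 40 °C) gives 10.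

## Further compounds

F1 | step 10 | 1-[2-hydroxy-4-(methoxymethoxy)-3-(3-methylbut-2-en-1-yl)phenyl]ethanone | CC(=O)c1ccc(OCOC)c(CC=C(C)C)c1O
F2 | step 10 | (E)-1-[2-hydroxy-4-(methoxymethoxy)-3-prenylphenyl]-3-[4-(methoxymethoxy)-3-prenylphenyl]prop-2-en-1-one | CC(C)=CCc1cc(/C=C/C(=O)c2ccc(OCOC)c(CC=C(C)C)c2O)ccc1OCOC
F3 | step 10 | racemic 7,4'-bis(methoxymethoxy)-8,3'-diprenylflavanone | CC(C)=CCc1cc(C2CC(=O)c3ccc(OCOC)c(CC=C(C)C)c3O2)ccc1OCOC
F4 | step 10 | (2R,4R)-7,4'-bis(methoxymethoxy)-8,3'-diprenylflavan-4-ol (2,4-cis) | CC(C)=CCc1cc([C@@H]2Oc3c(CC=C(C)C)c(OCOC)ccc3[C@H](O)C2)ccc1OCOC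
F5 | step 9 | 2-hydroxy-4-(methoxymethoxy)-3-(3-methylbut-2-en-1-yl)benzaldehyde | CC(C)=CCc1c(OCOC)ccc(C=O)c1O
F6 | step 9 | racemic 1-[2-hydroxy-4-(methoxymethoxy)-3-prenylphenyl]-3-[4-(methoxymethoxy)-3-prenylphenyl]prop-2-yn-1-ol | CC(C)=CCc1cc(C#CC(O)c2ccc(OCOC)c(CC=C(C)C)c2O)ccc1OCOC
F7 | step 11 | (2R,3R)-3-[diethoxy(methyl)silyloxy]-7,4'-bis(methoxymethoxy)-8,3'-diprenylflavanone | CC(C)=CCc1cc([C@H]2Oc3c(ccc(OCOC)c3CC=C(C)C)C(=O)[C@@H]2O[Si](C)(OCC)OCC)ccc1OCOC
F0 | step 12 | none | none
F8 | step 6 | 4-(allyloxy)benzaldehyde | C=CCOc1ccc(C=O)cc1
F9 | step 6 | 3-allyl-4-hydroxybenzaldehyde | C=CCc1cc(C=O)ccc1O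
A1 | alternative 1 | 4-(3-methylbut-2-en-1-yl)-3,5,7-trioxo-7-{(2R,3S)-3-[3-(3-methylbut-2-en-1-yl)-4-(triisopropylsilyloxy)phenyl]oxiran-2-yl}heptanal | CC(C)=CCc1cc([C@@H]2O[C@H]2C(=O)CC(=O)C(CC=C(C)C)C(=O)CC=O)ccc1O[Si](C(C)C)(C(C)C)C(C)C
A2 | alternative 1 | 4'-O-triisopropylsilyl-3-hydroxyglabrol, (2R,3R) | CC(C)=CCc1cc([C@H]2Oc3c(ccc(O)c3CC=C(C)C)C(=O)[C@@H]2O)ccc1O[Si](C(C)C)(C(C)C)C(C)C
A3 | alternative 2 | 2-hydroxy-3-(3-methylbut-2-en-1-yl)-4-(triisopropylsilyloxy)benzaldehyde | O=Cc1ccc(O[Si](C(C)C)(C(C)C)C(C)C)c(CC=C(C)C)c1O
A4 | alternative 2 | (E)-2-[3-(3-methylbut-2-en-1-yl)-4-(triisopropylsilyloxy)phenyl]ethenyl acetate | CC(=O)O/C=C/c1ccc(O[Si](C(C)C)(C(C)C)C(C)C)c(CC=C(C)C)c1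
A5 | alternative 2 | (2R,3S)-2,3-trans-4-methoxy-7,4'-bis(triisopropylsilyloxy)-8,3'-diprenylflavan-3-yl acetate (C4 epimers) | CC(C)=CCc1cc([C@H]2Oc3c(CC=C(C)C)c(O[Si](C(C)C)(C(C)C)C(C)C)ccc3C(OC)[C@@H]2OC(C)=O)ccc1O[Si](C(C)C)(C(C)C)C(C)C
A6 | alternative 3 | tert-butyl{[1-(4-(methoxymethoxy)-2-{(1S)-1-[4-(methoxymethoxy)-3-prenylphenyl]prop-2-en-1-yloxy}-3-prenylphenyl)ethenyl]oxy}dimethylsilane | C=C(O[Si](C)(C)C(C)(C)C)c1ccc(OCOC)c(CC=C(C)C)c1O[C@@H](C=C)c1ccc(OCOC)c(CC=C(C)C)c1
A7 | alternative 3 | (2S)-4-(tert-butyldimethylsilyloxy)-7-(methoxymethoxy)-2-[4-(methoxymethoxy)-3-prenylphenyl]-8-prenyl-2H-chromene | CC(C)=CCc1cc([C@H]2Oc3c(CC=C(C)C)c(OCOC)ccc3C(O[Si](C)(C)C(C)(C)C)=C2)ccc1OCOC
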